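## Retrosynthetic overview

1. The benzene ring is bought intact in 3,5-dimethoxybenzyl bromide (1); no ring is formed and the target has no stereocentre.
2. C–C (supporting): 1 and 1-bromodocosane (2, used as docosylmagnesium bromide 3) are the two halves of the benzylic CH2–CH2 bond of 1,3-dimethoxy-5-tricosylbenzene (4).
3. C–O (key): the phenolic C–O bond of target 5 is disconnected to 4 plus an oxygen-atom donor, that is, a direct C–H hydroxylation at the ring position flanked by the chain and one OMe (para to the other OMe).

Assumption: the target SMILES contains no stereocentre and no double-bond geometry, so "single enantiomer" needs no stereocontrol; the side chain is read as unbranched tricosyl (23 carbons).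

## Route

Step 1
Reactants: 1 3,5-dimethoxybenzyl bromide; 2 1-bromodocosane
Product: 4 1,3-dimethoxy-5-tricosylbenzene, via docosylmagnesium bromide 3 (not isolated)
Conditions: 2 (1.2 equiv), Mg (1.3 equiv), cat. I2, THF, 60 °C; then add warm to 1, Li2CuCl4 (3 mol%), THF, −10 °C → rt; aq. NH4Cl
Reagents that add atoms: none
Why: Kochi-type copper-catalysed sp3–sp3 cross-coupling, in which the alkylcuprate formed in the flask displaces the reactive benzylic bromide, the aryl methyl ethers are inert to the Grignard reagent at or below rt, and no stereocentre is created.

Step 2
Reactants: 4 1,3-dimethoxy-5-tricosylbenzene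
Product: 5 2,4-dimethoxy-6-tricosylphenol (the target)
Conditions: 3,5-dichloropyridine N-oxide (1.3 equiv), 3,6-di-tert-butyl-9-mesityl-10-phenylacridinium BF4 (5 mol%), degassed DCE (0.1 M), 450 nm LEDs, N2, 30 °C
Reagents that add atoms: 3,5-dichloropyridine N-oxide, [O-][n+]1cc(Cl)cc(Cl)c1
Why: Proposed new method: redox-neutral photocatalytic arene C–H hydroxylation by oxygen-atom transfer from an N-oxide, in which the excited acridinium (E* about +2.1 V vs SCE) oxidises 4 (about +1.4 to +1.5 V) to its arene radical cation, the N-oxide oxygen adds at one of the two equivalent ring positions para to one OMe and ortho to the chain, the resulting H–C–O–N+ σ-adduct loses its ipso proton with N–O cleavage (as in the base-induced collapse of N-alkoxypyridinium salts to carbonyl compounds) to give 3,5-dichloropyridine and the aryloxyl radical, and the acridine radical plus the released proton turn that radical into phenol 5 and regenerate the catalyst, with no O2 or terminal oxidant present so that over-oxidation to the quinone is limited; the closest known reaction types are acridinium-photoredox site-selective arene C–H amination through arene radical cations and O-atom transfer from pyridine N-oxides by nucleophilic addition and N–O cleavage (gold–alkyne oxidation); no stereocentre is formed.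

## Compound list

1 | 3,5-dimethoxybenzyl bromide (achiral) | COc1cc(CBr)cc(OC)c1 | starting material
2 | 1-bromodocosane (achiral) | CCCCCCCCCCCCCCCCCCCCCCBr | starting material
3 | docosylmagnesium bromide (achiral, formed in the flask) | CCCCCCCCCCCCCCCCCCCCCC[Mg]Br | intermediate
4 | 1,3-dimethoxy-5-tricosylbenzene (achiral) | CCCCCCCCCCCCCCCCCCCCCCCc1cc(OC)cc(OC)c1 | intermediate
5 | 2,4-dimethoxy-6-tricosylphenol (achiral) | CCCCCCCCCCCCCCCCCCCCCCCc1cc(OC)cc(OC)c1O | target

## Step count and risk

Total step count: 2.
Longest linear sequence: 2 steps (2 → 4 → 5, with 3 formed and consumed in the flask of step 1).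

Steps most likely to fail (the route has only two steps, so both are ranked and there is no third):

1. Step 2 (the proposed new step). The risks are:
   - The product phenol 5 is easier to oxidise than 4, so it will quench the excited catalyst as it builds up; this can stall the reaction, or give 2-methoxy-6-tricosyl-1,4-benzoquinone if air leaks in.
   - Some oxygen transfer may occur at the position between the two OMe groups, giving the isomeric 2,6-dimethoxy-4-tricosylphenol.
   - The radical cation may lose a benzylic proton instead of being trapped.
   - The N-oxide may itself be oxidised and abstract hydrogen from the chain.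

   Fallback with known chemistry, setting out from 4 and coming back to the route at 5: Vilsmeier–Haack formylation of 4 (POCl3, DMF, DCE, 0 → 70 °C, then aq. NaOAc) goes to the same ring position, as it does for 3,5-dimethoxytoluene, and gives 2,4-dimethoxy-6-tricosylbenzaldehyde F1. Baeyer–Villiger (Dakin-type) oxidation of F1 with mCPBA (CH2Cl2, rt) lets the electron-rich aryl group migrate to oxygen and gives 2,4-dimethoxy-6-tricosylphenyl formate F2. K2CO3 in MeOH/THF at rt then cleaves the formate to 5.

2. Step 1. The risks are:
   - Halogen–metal exchange and Wurtz coupling give the bibenzyl and the C44 alkane.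
   - Docosylmagnesium bromide crystallises from THF below about 30 °C, so it must be transferred warm.

   Fallback setting out from 2 and coming back to the route at 4: 2 is heated with PPh3 (toluene, 110 °C) to give docosyl(triphenyl)phosphonium bromide F3. Deprotonation with NaHMDS (THF, 0 °C) and addition of commercial 3,5-dimethoxybenzaldehyde (COc1cc(C=O)cc(OC)c1) give 1,3-dimethoxy-5-(tricos-1-en-1-yl)benzene F4 as a Z-major E/Z mixture. Hydrogenation (H2 1 atm, 10% Pd/C, EtOAc, 40 °C) removes the geometry and delivers 4.

Further compounds
F1 | step 2 | 2,4-dimethoxy-6-tricosylbenzaldehyde | CCCCCCCCCCCCCCCCCCCCCCCc1cc(OC)cc(OC)c1C=O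
F2 | step 2 | 2,4-dimethoxy-6-tricosylphenyl formate | CCCCCCCCCCCCCCCCCCCCCCCc1cc(OC)cc(OC)c1OC=O
F3 | step 1 | docosyl(triphenyl)phosphonium bromide | CCCCCCCCCCCCCCCCCCCCCC[P+](c1ccccc1)(c1ccccc1)c1ccccc1.[Br-]
F4 | step 1 | (Z)-1,3-dimethoxy-5-(tricos-1-en-1-yl)benzene (major isomer of the E/Z mixture) | CCCCCCCCCCCCCCCCCCCCC/C=C\c1cc(OC)cc(OC)c1
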